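**Plan**
1. Cuts: the dimethylchromene on ring B (O4'–CMe2 and C5'–CH, back to prenal), the 7-O-allyl group, then ring C at O1–C2 and at C3–C4.
2. Enabling feature: ring C (O1–C2–C3–C4) is fused to ring A at C8a and C4a, so ring A with O1 and C4 is a latent ortho-quinone methide (O1=C8a, C4a=C4) and C2–C3 with ring B is the enolate of an arylacetyl unit.
3. Forward: the ring B arylacetyl imidazole (from resorcinol) and the ring A silyloxybenzyl bromide (from 2,4-dihydroxybenzaldehyde) are joined in a carbene-catalysed [4+2] annulation that forms C3–C4 and O1–C2 and closes ring C as a lactone.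
4. The lactone is reduced and ring C is closed again as the cyclic ether (Mitsunobu); MOM removal and prenal annulation build the chromene on ring B, and deallylation ends the route.
5. Stereochemistry: C3 (R), the only stereocentre, is set by the chiral triazolium carbene in the annulation and secured by immediate reduction of the lactone.

Key step: step 10

Remark: isoflavan numbering is used throughout (ring C = O1, C2, C3, C4; ring A = C4a–C8a; ring B primed).
Assumption: the (5aR,10bS) antipode of the N-mesityl aminoindanol-derived triazolium salt is taken to deliver the 3R lactone. If a trial run shows the opposite sense, the mirror-image (5aS,10bR) salt is used and nothing else changes.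

**Route**

Step 1
Reactants: 1 resorcinol
Product: 2 1,3-bis(methoxymethoxy)benzene
Conditions: NaH, MOMCl, DMF, 0 °C → rt
Reagents that add atoms: chloromethyl methyl ether (MOMCl), COCCl
Why: Williamson etherification of both phenoxides gives the bis-acetal, whose OMOM groups later direct both ring lithiations.

Step 2
Reactants: 2 1,3-bis(methoxymethoxy)benzene; 3 prenyl bromide (1-bromo-3-methylbut-2-ene)
Product: 5 1,3-bis(methoxymethoxy)-2-(3-methylbut-2-enyl)benzene, via aryllithium 4 (not isolated)
Conditions: n-BuLi, THF, 0 °C → rt; CuI (10 mol %), then 3, −78 °C → rt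
Reagents that add atoms: none
Why: Directed ortho-metalation occurs at C2 between the two cooperating OMOM groups, and the aryllithium is alkylated at the primary carbon of prenyl bromide (SN2), CuI suppressing the SN2' pathway.

Step 3
Reactants: 5 1,3-bis(methoxymethoxy)-2-(3-methylbut-2-enyl)benzene; 6 ethylene oxide (oxirane)
Product: 8 2-[2,4-bis(methoxymethoxy)-3-(3-methylbut-2-enyl)phenyl]ethanol, via aryllithium 7 (not isolated)
Conditions: n-BuLi, TMEDA, THF, −20 → 0 °C; 6 (THF solution), 0 °C → rt; H2O
Reagents that add atoms: none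
Why: A second directed ortho-metalation next to an OMOM group gives aryllithium 7, which opens the epoxide by SN2 attack and installs the two-carbon arm that becomes C3 and C2.

Step 4
Reactants: 8 2-[2,4-bis(methoxymethoxy)-3-(3-methylbut-2-enyl)phenyl]ethanol
Product: 10 [2,4-bis(methoxymethoxy)-3-(3-methylbut-2-enyl)phenyl]acetic acid, via arylacetaldehyde 9 (not isolated)
Conditions: TEMPO (2,2,6,6-tetramethylpiperidin-1-oxyl, 20 mol %), PhI(OAc)2, MeCN/H2O, rt
Reagents that add atoms: water, O
Why: Oxoammonium-mediated oxidation with PhI(OAc)2 as terminal oxidant takes the primary alcohol through aldehyde 9 and its hydrate to the acid without electrophilic halogen, so the prenyl alkene and the electron-rich ring should be left alone.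

Step 5
Reactants: 10 [2,4-bis(methoxymethoxy)-3-(3-methylbut-2-enyl)phenyl]acetic acid
Product: 11 2-[2,4-bis(methoxymethoxy)-3-(3-methylbut-2-enyl)phenyl]-1-(imidazol-1-yl)ethanone
Conditions: CDI, CH2Cl2, rt; used without storage
Reagents that add atoms: 1,1'-carbonyldiimidazole (CDI), O=C(n1ccnc1)n1ccnc1
Why: Acyl transfer from CDI gives the N-acyl imidazole with loss of CO2 and imidazole, a standard carboxylic acid activation.

Step 6
Reactants: 12 2,4-dihydroxybenzaldehyde
Product: 13 4-(allyloxy)-2-hydroxybenzaldehyde
Conditions: allyl bromide, CsHCO3, MeCN, 60 °C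
Reagents that add atoms: allyl bromide, C=CCBr
Why: Williamson etherification is selective for the 4-OH because the 2-OH is hydrogen-bonded to the aldehyde and is less nucleophilic under bicarbonate conditions.

Step 7
Reactants: 13 4-(allyloxy)-2-hydroxybenzaldehyde
Product: 14 4-(allyloxy)-2-[(tert-butyldimethylsilyl)oxy]benzaldehyde
Conditions: TBSCl, imidazole, DMF, rt
Reagents that add atoms: tert-butyldimethylsilyl chloride (TBSCl), CC(C)(C)[Si](C)(C)Cl
Why: Imidazole-promoted silylation of the remaining phenol installs the fluoride-labile aryl silyl ether that later triggers quinone methide formation.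

Step 8
Reactants: 14 4-(allyloxy)-2-[(tert-butyldimethylsilyl)oxy]benzaldehyde
Product: 15 {4-(allyloxy)-2-[(tert-butyldimethylsilyl)oxy]phenyl}methanol
Conditions: NaBH4, MeOH/THF, 0 °C, short reaction time; pH 7 buffer
Reagents that add atoms: none
Why: Borohydride reduction of the aldehyde at low temperature and with a neutral quench should give the benzylic alcohol before the silyl group can migrate from the phenolic to the benzylic oxygen.

Step 9
Reactants: 15 {4-(allyloxy)-2-[(tert-butyldimethylsilyl)oxy]phenyl}methanol
Product: 16 [5-(allyloxy)-2-(bromomethyl)phenoxy](tert-butyl)dimethylsilane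
Conditions: CBr4, PPh3, CH2Cl2, 0 °C; used at once
Reagents that add atoms: carbon tetrabromide, BrC(Br)(Br)Br
Why: Appel bromination under neutral conditions converts the benzylic alcohol into the bromide without acid that could cleave the aryl silyl ether.

Step 10
Reactants: 11 2-[2,4-bis(methoxymethoxy)-3-(3-methylbut-2-enyl)phenyl]-1-(imidazol-1-yl)ethanone; 16 [5-(allyloxy)-2-(bromomethyl)phenoxy](tert-butyl)dimethylsilane
Product: 18 (3R)-7-(allyloxy)-3-[2,4-bis(methoxymethoxy)-3-(3-methylbut-2-enyl)phenyl]chroman-2-one, via ortho-quinone methide 17 (not isolated)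
Conditions: (5aR,10bS)-2-mesityl-5a,10b-dihydro-4H,6H-indeno[2,1-b][1,2,4]triazolo[4,3-d][1,4]oxazin-2-ium tetrafluoroborate (15 mol %), CsF, 18-crown-6, 4 Å MS, THF, −20 → 0 °C; pH 7 quench, rapid filtration
Reagents that add atoms: none
Why: Fluoride cleaves the aryl silyl ether of 16 and the phenoxide expels bromide (1,4-elimination) to give ortho-quinone methide 17, while the carbene freed from the triazolium salt is acylated by 11 and the acyl azolium is deprotonated by the released imidazolide to the azolium enolate. Conjugate addition of the enolate carbon to the exocyclic methylene forms C3–C4 and rearomatises ring A, and the resulting phenoxide attacks the acyl azolium carbonyl (O1–C2), so ring C closes as a six-membered lactone by 6-exo-trig addition–elimination with release of the carbene; this is the known carbene-catalysed formal [4+2] annulation of acyl-imidazole-derived azolium enolates with fluoride-generated ortho-quinone methides. C3 is the only new stereocentre and is under catalyst control: the fused indane wall of the aminoindanol triazolium shields one enolate face, so the methide is taken up on the open face. The step needs chemoselective C-alkylation by the enolate over self-condensation of 17 or its capture by imidazole, which slow release of 17 at low temperature and the stabilising 7-allyloxy group para to C4a should secure. It also needs the acidic C3–H to keep its configuration, which the twisted, electron-rich 2',4'-dialkoxyaryl group, the low temperature and the immediate reduction in step 11 should secure.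

Step 11
Reactants: 18 (3R)-7-(allyloxy)-3-[2,4-bis(methoxymethoxy)-3-(3-methylbut-2-enyl)phenyl]chroman-2-one
Product: 19 5-(allyloxy)-2-{(2R)-2-[2,4-bis(methoxymethoxy)-3-(3-methylbut-2-enyl)phenyl]-3-hydroxypropyl}phenol
Conditions: LiAlH4, THF, −20 → 0 °C; aqueous work-up
Reagents that add atoms: none
Why: Hydride reduction of the aryl ester (lactone) to the phenol and primary alcohol should outrun enolisation, after which C3–H is no longer acidic and the configuration is fixed.

Step 12
Reactants: 19 5-(allyloxy)-2-{(2R)-2-[2,4-bis(methoxymethoxy)-3-(3-methylbut-2-enyl)phenyl]-3-hydroxypropyl}phenol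
Product: 20 (3R)-7-(allyloxy)-3-[2,4-bis(methoxymethoxy)-3-(3-methylbut-2-enyl)phenyl]chromane
Conditions: PPh3, DIAD, THF, 0 °C → rt
Reagents that add atoms: none
Why: In this intramolecular Mitsunobu etherification the phenol, the only acidic pronucleophile, displaces the activated primary alcohol in a 6-exo-tet closure that does not touch the adjacent stereocentre.

Step 13
Reactants: 20 (3R)-7-(allyloxy)-3-[2,4-bis(methoxymethoxy)-3-(3-methylbut-2-enyl)phenyl]chromane
Product: 21 4-[(3R)-7-(allyloxy)chroman-3-yl]-2-(3-methylbut-2-enyl)benzene-1,3-diol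
Conditions: HCl (3 M aq., catalytic), MeOH, 40 °C
Reagents that add atoms: none
Why: Acid-catalysed acetal exchange with methanol removes both MOM groups, and the mild temperature should keep the 2'-phenol from adding to the prenyl double bond.

Step 14
Reactants: 21 4-[(3R)-7-(allyloxy)chroman-3-yl]-2-(3-methylbut-2-enyl)benzene-1,3-diol; 22 prenal (3-methylbut-2-enal)
Product: 24 6-[(3R)-7-(allyloxy)chroman-3-yl]-2,2-dimethyl-8-(3-methylbut-2-enyl)-2H-chromen-7-ol, via oxatriene 23 (not isolated)
Conditions: ethylenediammonium diacetate (20 mol %), toluene, reflux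
Reagents that add atoms: none
Why: Amine-salt-catalysed Knoevenagel-type condensation of prenal at C5', the only free position ortho or para to a hydroxyl, gives oxatriene 23, which closes onto the 4'-oxygen by oxa-6π electrocyclisation (formal [3+3] chromenylation); the 2'-OH has no free ortho carbon and the 7-oxygen is masked as its allyl ether.

Step 15
Reactants: 24 6-[(3R)-7-(allyloxy)chroman-3-yl]-2,2-dimethyl-8-(3-methylbut-2-enyl)-2H-chromen-7-ol
Product: 25 6-[(3R)-7-hydroxychroman-3-yl]-2,2-dimethyl-8-(3-methylbut-2-enyl)-2H-chromen-7-ol (CNP0331403.1)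
Conditions: Pd(PPh3)4 (5 mol %), morpholine, THF, rt
Reagents that add atoms: none
Why: Zerovalent palladium ionises the aryl allyl ether to a π-allyl complex that morpholine captures (Tsuji–Trost deallylation), freeing the 7-OH without touching the prenyl group or the chromene.

**Compound list**
1 | resorcinol | Oc1cccc(O)c1 | starting material
2 | 1,3-bis(methoxymethoxy)benzene | COCOc1cccc(OCOC)c1 | intermediate
3 | prenyl bromide (1-bromo-3-methylbut-2-ene) | CC(C)=CCBr | starting material
4 | [2,6-bis(methoxymethoxy)phenyl]lithium | [Li]c1c(OCOC)cccc1OCOC | intermediate (not isolated)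
5 | 1,3-bis(methoxymethoxy)-2-(3-methylbut-2-enyl)benzene | COCOc1cccc(OCOC)c1CC=C(C)C | intermediate
6 | ethylene oxide (oxirane) | C1CO1 | starting material
7 | [2,4-bis(methoxymethoxy)-3-(3-methylbut-2-enyl)phenyl]lithium | [Li]c1ccc(OCOC)c(CC=C(C)C)c1OCOC | intermediate (not isolated)
8 | 2-[2,4-bis(methoxymethoxy)-3-(3-methylbut-2-enyl)phenyl]ethanol | OCCc1ccc(OCOC)c(CC=C(C)C)c1OCOC | intermediate
9 | [2,4-bis(methoxymethoxy)-3-(3-methylbut-2-enyl)phenyl]acetaldehyde | O=CCc1ccc(OCOC)c(CC=C(C)C)c1OCOC | intermediate (not isolated)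
10 | [2,4-bis(methoxymethoxy)-3-(3-methylbut-2-enyl)phenyl]acetic acid | OC(=O)Cc1ccc(OCOC)c(CC=C(C)C)c1OCOC | intermediate
11 | 2-[2,4-bis(methoxymethoxy)-3-(3-methylbut-2-enyl)phenyl]-1-(imidazol-1-yl)ethanone | O=C(Cc1ccc(OCOC)c(CC=C(C)C)c1OCOC)n1ccnc1 | intermediate
12 | 2,4-dihydroxybenzaldehyde | O=Cc1ccc(O)cc1O | starting material
13 | 4-(allyloxy)-2-hydroxybenzaldehyde | C=CCOc1ccc(C=O)c(O)c1 | intermediate
14 | 4-(allyloxy)-2-[(tert-butyldimethylsilyl)oxy]benzaldehyde | C=CCOc1ccc(C=O)c(O[Si](C)(C)C(C)(C)C)c1 | intermediate
15 | {4-(allyloxy)-2-[(tert-butyldimethylsilyl)oxy]phenyl}methanol | C=CCOc1ccc(CO)c(O[Si](C)(C)C(C)(C)C)c1 | intermediate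
16 | [5-(allyloxy)-2-(bromomethyl)phenoxy](tert-butyl)dimethylsilane | C=CCOc1ccc(CBr)c(O[Si](C)(C)C(C)(C)C)c1 | intermediate
17 | 3-(allyloxy)-6-methylidenecyclohexa-2,4-dien-1-one | C=CCOC1=CC(=O)C(=C)C=C1 | intermediate (not isolated)
18 | (3R)-7-(allyloxy)-3-[2,4-bis(methoxymethoxy)-3-(3-methylbut-2-enyl)phenyl]chroman-2-one | O=C1Oc2cc(OCC=C)ccc2C[C@@H]1c1ccc(OCOC)c(CC=C(C)C)c1OCOC | intermediate
19 | 5-(allyloxy)-2-{(2R)-2-[2,4-bis(methoxymethoxy)-3-(3-methylbut-2-enyl)phenyl]-3-hydroxypropyl}phenol | OC[C@H](Cc1ccc(OCC=C)cc1O)c1ccc(OCOC)c(CC=C(C)C)c1OCOC | intermediate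
20 | (3R)-7-(allyloxy)-3-[2,4-bis(methoxymethoxy)-3-(3-methylbut-2-enyl)phenyl]chromane | COCOc1ccc([C@@H]2COc3cc(OCC=C)ccc3C2)c(OCOC)c1CC=C(C)C | intermediate
21 | 4-[(3R)-7-(allyloxy)chroman-3-yl]-2-(3-methylbut-2-enyl)benzene-1,3-diol | Oc1ccc([C@@H]2COc3cc(OCC=C)ccc3C2)c(O)c1CC=C(C)C | intermediate
22 | prenal (3-methylbut-2-enal) | CC(C)=CC=O | starting material
23 | 4-[(3R)-7-(allyloxy)chroman-3-yl]-3-hydroxy-6-(3-methylbut-2-enylidene)-2-(3-methylbut-2-enyl)cyclohexa-2,4-dien-1-one | CC(C)=CCC1=C(O)C([C@@H]2COc3cc(OCC=C)ccc3C2)=CC(=CC=C(C)C)C1=O | intermediate (not isolated)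
24 | 6-[(3R)-7-(allyloxy)chroman-3-yl]-2,2-dimethyl-8-(3-methylbut-2-enyl)-2H-chromen-7-ol | CC(C)=CCc1c(O)c([C@@H]2COc3cc(OCC=C)ccc3C2)cc2c1OC(C)(C)C=C2 | intermediate
25 | 6-[(3R)-7-hydroxychroman-3-yl]-2,2-dimethyl-8-(3-methylbut-2-enyl)-2H-chromen-7-ol | CC(C)=CCc1c(O)c([C@@H]2COc3cc(O)ccc3C2)cc2c1OC(C)(C)C=C2 | target

**Count**
Total steps: 15. Longest linear sequence: 11 steps (steps 1–5, then 10–15); the ring A fragment takes 4 steps (6–9).

**Steps most likely to fail**

Step 10. The enantiomeric purity may be lost, either by poor facial selectivity of the α-aryl azolium enolate or by base-mediated enolisation of the 3-aryl lactone before it is reduced. The quinone methide may also be consumed by imidazole or by self-condensation. The fallback sets out from acid 10 (with bromide 16) and comes back at diol 19, making the same C3–C4 bond by auxiliary control. Acid 10 is converted through its pivalic mixed anhydride (PivCl, Et3N, THF, −20 °C) and lithiated (R)-4-benzyl-1,3-oxazolidin-2-one into the N-acyl oxazolidinone F1. Its chelated sodium Z-enolate (NaN(SiMe3)2, THF, −78 °C) is alkylated by 16 on the face away from the benzyl group to give the alkylated imide F2 with the 2R centre. LiBH4 (THF, MeOH, 0 °C) removes the auxiliary reductively to give the silyl-protected alcohol F3, and Bu4NF (THF, 0 °C) frees the phenol to give 19, which continues with step 12.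

Step 3. Deprotonation may occur at the benzylic and allylic CH2 of the prenyl group instead of at the ring, or ring metalation may be incomplete, so that the two-carbon arm is installed in low yield or at the wrong site. The fallback sets out from 2 and comes back at alcohol 8 through aryllithium 7, replacing deprotonation by halogen–metal exchange. Compound 2 is brominated para to one OMOM group (NBS, MeCN, 0 °C) to give 1-bromo-2,4-bis(methoxymethoxy)benzene F4. LiN(i-Pr)2 (THF, −78 °C) removes the proton between the two OMOM groups, and prenylation with 3 (CuI cat.) gives 1-bromo-2,4-bis(methoxymethoxy)-3-(3-methylbut-2-enyl)benzene F5. Bromine–lithium exchange (t-BuLi, 2 equiv, THF, −78 °C) then generates 7 regiospecifically, and ethylene oxide 6 converts it into 8.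

Step 14. Condensation of the non-acylated resorcinol with prenal may be sluggish, and prenal may oligomerise at reflux, so that the chromene forms in low yield. The fallback sets out from 21 and comes back at 24 by a propargyl ether rearrangement. The less hindered 4'-OH of 21 is etherified with 3-chloro-3-methylbut-1-yne (CuCl2 cat., DBU, MeCN, 0 °C) to give the 1,1-dimethylpropargyl ether F6. Heating in xylene at 130 °C should bring about aryl propargyl Claisen rearrangement to C5' (the other ortho position carries the prenyl group), enolisation, 1,5-hydrogen shift and oxa-6π closure to 24. The simple allyl ether at C7 rearranges only at much higher temperature and should persist.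

**Further compounds**
F1 | step 10 | (4R)-4-benzyl-3-{[2,4-bis(methoxymethoxy)-3-(3-methylbut-2-enyl)phenyl]acetyl}-1,3-oxazolidin-2-one | O=C1OC[C@@H](Cc2ccccc2)N1C(=O)Cc3ccc(OCOC)c(CC=C(C)C)c3OCOC
F2 | step 10 | (4R)-3-[(2R)-3-{4-(allyloxy)-2-[(tert-butyldimethylsilyl)oxy]phenyl}-2-[2,4-bis(methoxymethoxy)-3-(3-methylbut-2-enyl)phenyl]propanoyl]-4-benzyl-1,3-oxazolidin-2-one | O=C1OC[C@@H](Cc2ccccc2)N1C(=O)[C@H](Cc3ccc(OCC=C)cc3O[Si](C)(C)C(C)(C)C)c4ccc(OCOC)c(CC=C(C)C)c4OCOC
F3 | step 10 | (2R)-3-{4-(allyloxy)-2-[(tert-butyldimethylsilyl)oxy]phenyl}-2-[2,4-bis(methoxymethoxy)-3-(3-methylbut-2-enyl)phenyl]propan-1-ol | OC[C@H](Cc1ccc(OCC=C)cc1O[Si](C)(C)C(C)(C)C)c1ccc(OCOC)c(CC=C(C)C)c1OCOC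
F4 | step 3 | 1-bromo-2,4-bis(methoxymethoxy)benzene | COCOc1ccc(Br)c(OCOC)c1
F5 | step 3 | 1-bromo-2,4-bis(methoxymethoxy)-3-(3-methylbut-2-enyl)benzene | COCOc1ccc(Br)c(OCOC)c1CC=C(C)C
F6 | step 14 | 6-[(3R)-7-(allyloxy)chroman-3-yl]-3-[(2-methylbut-3-yn-2-yl)oxy]-2-(3-methylbut-2-enyl)phenol | C#CC(C)(C)Oc1ccc([C@@H]2COc3cc(OCC=C)ccc3C2)c(O)c1CC=C(C)C
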